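## Retrosynthetic overview

- The strategy rests on the cyclohexene ring C1'–C6'. Its C3'=C4' double bond (methyl on C3') lies between the C2' methine stereocentre and C5', next to the quaternary C1'. This is the pattern left by a [4+2] cycloaddition that forms C1'–C2' and C5'–C6'.
- That ring is made first, by an enantioselective Diels–Alder reaction of a 2-silyloxy-3-methylpenta-1,3-diene with a 2-(silyloxymethyl)acrolein. The endo formyl carbon is reduced to the C1' methyl, the silyl enol ether is reduced to C3'=C4' through its triflate, and the silyloxymethyl arm becomes the first chain carbon.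
- The chain is grown through a vinyl group, hydroboration and B-alkyl Suzuki coupling with the (E)-enol triflate of ethyl acetoacetate, giving the (E)-trisubstituted allylic carbonate.
- The chromene O1–C2 bond comes from a palladium-catalysed asymmetric allylic etherification of a vinylphenol. The phenol is made from 1,2,3-trimethoxybenzene through a C2v-symmetric resorcinol aldehyde whose two hydroxyls are equivalent.
- Ring order: the benzene ring is bought, the cyclohexene ring is closed in step 4, and the pyran ring is closed last by ring-closing metathesis (C3=C4, step 23).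

Key step: step 4

Remark on locants: primed locants C1'–C6' denote the cyclohexene ring (C1' quaternary); chromene atoms are unprimed. The two ring stereocentres keep the spatial arrangement set in step 4 throughout; their CIP letters change only because substituent priorities change.

Assumption on the Diels–Alder face: the (S)-prolinol-derived oxazaborolidinium ion is assumed, from the usual two-point binding model for 2-substituted acroleins, to give the adduct as drawn; if a trial run shows the opposite sense, the (R)-catalyst is used with nothing else changed.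

Assumption on the allylic etherification: the (R,R)-ligand is assumed to give the (R)-configured tertiary ether from the (E)-carbonate; if a trial run shows the opposite sense, the (S,S)-ligand is used.

## Route

Step 1
Reactants: 1 (E)-3-methylpent-3-en-2-one
Product: 3 (E)-3-methyl-2-(triisopropylsilyloxy)penta-1,3-diene, via lithium dienolate 2 (not isolated)
Conditions: LiN(i-Pr)2, THF, −78 °C; then i-Pr3SiOTf, −78 to 0 °C
Reagents that add atoms: triisopropylsilyl trifluoromethanesulfonate, CC(C)[Si](OS(=O)(=O)C(F)(F)F)(C(C)C)C(C)C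
Why: Kinetic deprotonation of the enone at the α'-methyl group gives the cross-conjugated lithium dienolate, and its O-silylation (silyl enol ether formation) should give the 2-silyloxydiene with the (E)-trisubstituted alkene untouched.

Step 2
Reactants: 4 2-methylenepropane-1,3-diol
Product: 5 2-[(triisopropylsilyloxy)methyl]prop-2-en-1-ol
Conditions: 4 (3 equiv), i-Pr3SiCl (1 equiv), imidazole, DMF, 0 °C to rt
Reagents that add atoms: chlorotriisopropylsilane, CC(C)[Si](Cl)(C(C)C)C(C)C
Why: Statistical monosilylation of a symmetrical diol used in excess should give the mono ether; the triisopropylsilyl group is chosen for this arm so that the alkyl silyl ether later outlasts the fluoride-triggered enol triflation.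

Step 3
Reactants: 5 2-[(triisopropylsilyloxy)methyl]prop-2-en-1-ol
Product: 6 2-[(triisopropylsilyloxy)methyl]prop-2-enal
Conditions: MnO2, CH2Cl2, rt
Reagents that add atoms: none
Why: MnO2 oxidises allylic alcohols selectively to enals and leaves the silyl ether alone.

Step 4
Reactants: 3 (E)-3-methyl-2-(triisopropylsilyloxy)penta-1,3-diene, 6 2-[(triisopropylsilyloxy)methyl]prop-2-enal
Product: 7 (1S,2R)-2,3-dimethyl-4-(triisopropylsilyloxy)-1-[(triisopropylsilyloxy)methyl]cyclohex-3-ene-1-carbaldehyde (formyl cis to the C2' methyl)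
Conditions: (S)-3,3-diphenyl-1-(o-tolyl)tetrahydro-1H,3H-pyrrolo[1,2-c][1,3,2]oxazaborole (20 mol %), (CF3SO2)2NH (18 mol %), CH2Cl2, −78 °C
Reagents that add atoms: none
Why: The oxazaborolidinium ion binds the formyl oxygen of 6 (formyl C–H···O contact to the ring oxygen, enal s-trans) and lowers its LUMO, and the s-cis diene 3 then adds in a concerted but asynchronous [4+2] cycloaddition in which the silyloxy-activated CH2 terminus bonds to the β-carbon (C5'–C6') ahead of the bond from the methyl-bearing terminus to the α-carbon (C1'–C2'). The closest known reaction type is the enantioselective Diels–Alder reaction of 2-substituted acroleins with 2-silyloxy-1,3-dienes under cationic oxazaborolidine catalysis. The one ring formed, the cyclohexene C1'–C6', is closed by this intermolecular cycloaddition, four carbons coming from the diene and two from the dienophile, with the silyl enol ether left at C3'=C4'. C1' is set by the catalyst, whose carbinol-carbon phenyl group covers one face of the bound enal so that the diene adds to the open face, and C2' is set relative to C1' by the endo orientation of the formyl group toward the (E)-configured methyl terminus, which puts CHO cis to the C2' methyl. The step needs regio-, endo- and face selectivity: the 2-silyloxy group (para rule) and the terminal methyl group (ortho rule) direct to the same regioisomer, the boron-bound formyl group is the endo-directing substituent with an acyclic diene, and face selectivity rests on the two-point binding of the aldehyde. The triisopropylsilyl groups on both partners should resist the acidic catalyst at −78 °C.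

Step 5
Reactants: 7 (1S,2R)-2,3-dimethyl-4-(triisopropylsilyloxy)-1-[(triisopropylsilyloxy)methyl]cyclohex-3-ene-1-carbaldehyde
Product: 8 [(1R,2S)-2,3-dimethyl-4-(triisopropylsilyloxy)-1-[(triisopropylsilyloxy)methyl]cyclohex-3-en-1-yl]methanol
Conditions: NaBH4, MeOH/THF, 0 °C
Reagents that add atoms: none
Why: Borohydride reduction of the hindered aldehyde should give the neopentyl alcohol, and neither the silyl ether nor the silyl enol ether reacts under these fluoride-free basic conditions.

Step 6
Reactants: 8 [(1R,2S)-2,3-dimethyl-4-(triisopropylsilyloxy)-1-[(triisopropylsilyloxy)methyl]cyclohex-3-en-1-yl]methanol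
Product: 9 [(1S,2S)-2,3-dimethyl-4-(triisopropylsilyloxy)-1-[(triisopropylsilyloxy)methyl]cyclohex-3-en-1-yl]methyl methanesulfonate
Conditions: CH3SO2Cl, Et3N, CH2Cl2, 0 °C
Reagents that add atoms: methanesulfonyl chloride, CS(=O)(=O)Cl
Why: Sulfonylation of the only free hydroxyl activates the former formyl carbon for hydride displacement.

Step 7
Reactants: 9 [(1S,2S)-2,3-dimethyl-4-(triisopropylsilyloxy)-1-[(triisopropylsilyloxy)methyl]cyclohex-3-en-1-yl]methyl methanesulfonate
Product: 10 triisopropyl{[(1R,2S)-1,2,3-trimethyl-4-(triisopropylsilyloxy)cyclohex-3-en-1-yl]methoxy}silane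
Conditions: LiEt3BH, THF, 0 to 65 °C
Reagents that add atoms: none
Why: Hydride displacement of a neopentyl sulfonate by lithium triethylborohydride should turn the former formyl carbon into the C1' methyl group cis to the C2' methyl, both silyl ethers being inert to hydride.

Step 8
Reactants: 10 triisopropyl{[(1R,2S)-1,2,3-trimethyl-4-(triisopropylsilyloxy)cyclohex-3-en-1-yl]methoxy}silane
Product: 12 (3S,4R)-2,3,4-trimethyl-4-[(triisopropylsilyloxy)methyl]cyclohex-1-en-1-yl trifluoromethanesulfonate, via cesium enolate 11 (not isolated)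
Conditions: CsF, PhN(SO2CF3)2, 1,2-dimethoxyethane, rt
Reagents that add atoms: N-phenylbis(trifluoromethanesulfonimide), O=S(=O)(N(c1ccccc1)S(=O)(=O)C(F)(F)F)C(F)(F)F
Why: Fluoride cleaves the silyl enol ether far faster than the primary alkyl silyl ether because the enolate is the better leaving group, and the cesium enolate is O-triflated in place so that the tetrasubstituted enolate regiochemistry is kept (fluoride-induced enol triflation).

Step 9
Reactants: 12 (3S,4R)-2,3,4-trimethyl-4-[(triisopropylsilyloxy)methyl]cyclohex-1-en-1-yl trifluoromethanesulfonate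
Product: 13 triisopropyl{[(1R,2R)-1,2,3-trimethylcyclohex-3-en-1-yl]methoxy}silane
Conditions: Pd(OAc)2 (5 mol %), PPh3 (10 mol %), HCO2H, n-Bu3N, DMF, 60 °C
Reagents that add atoms: none
Why: Palladium-catalysed formate reduction of an enol triflate (oxidative addition to zerovalent palladium, formate exchange, decarboxylation, reductive elimination) should replace OTf by H without moving the C3'=C4' double bond.

Step 10
Reactants: 13 triisopropyl{[(1R,2R)-1,2,3-trimethylcyclohex-3-en-1-yl]methoxy}silane
Product: 14 [(1R,2R)-1,2,3-trimethylcyclohex-3-en-1-yl]methanol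
Conditions: n-Bu4NF, THF, rt to 50 °C
Reagents that add atoms: none
Why: Fluoride desilylation frees the neopentyl alcohol, no other fluoride-labile group being left.

Step 11
Reactants: 14 [(1R,2R)-1,2,3-trimethylcyclohex-3-en-1-yl]methanol
Product: 15 (1R,2R)-1,2,3-trimethylcyclohex-3-ene-1-carbaldehyde
Conditions: Dess–Martin periodinane, CH2Cl2, 0 °C to rt
Reagents that add atoms: none
Why: Dess–Martin oxidation should give the aldehyde, which cannot epimerise because its α-carbon is quaternary.

Step 12
Reactants: 15 (1R,2R)-1,2,3-trimethylcyclohex-3-ene-1-carbaldehyde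
Product: 16 (1S,2R)-1-ethenyl-1,2,3-trimethylcyclohex-3-ene
Conditions: CH3PPh3Br, KOt-Bu, THF, 0 °C to rt; pentane work-up, careful concentration
Reagents that add atoms: methyltriphenylphosphonium bromide, C[P+](c1ccccc1)(c1ccccc1)c1ccccc1.[Br-]
Why: Wittig methylenation of a non-enolisable hindered aldehyde should give the terminal vinyl group that carries the second chain carbon.

Step 13
Reactants: 17 ethyl acetoacetate
Product: 19 ethyl (2E)-3-{[(trifluoromethyl)sulfonyl]oxy}but-2-enoate, via tetramethylammonium enolate 18 (not isolated)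
Conditions: aq. Me4NOH, hexanes, 5 °C; then (CF3SO2)2O
Reagents that add atoms: trifluoromethanesulfonic anhydride, O=S(=O)(OS(=O)(=O)C(F)(F)F)C(F)(F)F
Why: With a non-coordinating ammonium counter-ion the β-keto ester enolate is not chelated and should be O-triflated in its (E) form (stereoselective enol triflate formation from β-keto esters).

Step 14
Reactants: 16 (1S,2R)-1-ethenyl-1,2,3-trimethylcyclohex-3-ene, 19 ethyl (2E)-3-{[(trifluoromethyl)sulfonyl]oxy}but-2-enoate
Product: 21 ethyl (2E)-3-methyl-5-[(1S,2S)-1,2,3-trimethylcyclohex-3-en-1-yl]pent-2-enoate, via B-alkyl-9-BBN 20 (not isolated)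
Conditions: 9-BBN, THF, 0 °C to rt; then 19, PdCl2(dppf) (5 mol %; dppf = 1,1'-bis(diphenylphosphino)ferrocene), K3PO4 (aq), DMF, 50 °C
Reagents that add atoms: none
Why: 9-BBN should hydroborate the monosubstituted vinyl group anti-Markovnikov in preference to the trisubstituted ring alkene, and the B-alkyl Suzuki–Miyaura coupling with the enol triflate proceeds with retention of alkene geometry to give the (E)-enoate.

Step 15
Reactants: 21 ethyl (2E)-3-methyl-5-[(1S,2S)-1,2,3-trimethylcyclohex-3-en-1-yl]pent-2-enoate
Product: 22 (2E)-3-methyl-5-[(1S,2S)-1,2,3-trimethylcyclohex-3-en-1-yl]pent-2-en-1-ol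
Conditions: i-Bu2AlH, CH2Cl2, −78 °C
Reagents that add atoms: none
Why: 1,2-Reduction of the conjugated ester by i-Bu2AlH should give the (E)-allylic alcohol without touching either alkene.

Step 16
Reactants: 22 (2E)-3-methyl-5-[(1S,2S)-1,2,3-trimethylcyclohex-3-en-1-yl]pent-2-en-1-ol
Product: 23 methyl (2E)-3-methyl-5-[(1S,2S)-1,2,3-trimethylcyclohex-3-en-1-yl]pent-2-en-1-yl carbonate
Conditions: ClCO2CH3, pyridine, CH2Cl2, 0 °C
Reagents that add atoms: methyl chloroformate, COC(=O)Cl
Why: Acylation of the primary allylic alcohol gives the carbonate leaving group, which later supplies its own methoxide base on ionisation.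

Step 17
Reactants: 24 1,2,3-trimethoxybenzene
Product: 25 1,5-dibromo-2,3,4-trimethoxybenzene
Conditions: N-bromosuccinimide (2.1 equiv), MeCN, 0 °C to rt
Reagents that add atoms: N-bromosuccinimide, O=C1CCC(=O)N1Br
Why: Electrophilic aromatic bromination should occur twice at the two equivalent positions ortho and para to the outer methoxy groups (C4 and C6), the twisted central methoxy group activating C5 only weakly.

Step 18
Reactants: 25 1,5-dibromo-2,3,4-trimethoxybenzene
Product: 26 4,5,6-trimethoxybenzene-1,3-diol
Conditions: Pd2(dba)3 (2 mol %), t-BuXPhos (2-di-tert-butylphosphino-2',4',6'-triisopropylbiphenyl, 8 mol %), KOH, 1,4-dioxane/H2O, 100 °C; then aq. HCl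
Reagents that add atoms: potassium hydroxide, [K+].[OH-]
Why: Palladium-catalysed hydroxylation of aryl bromides with hydroxide (C–O coupling driven by the bulky biarylphosphine) should replace both bromines and give the C2v-symmetric resorcinol.

Step 19
Reactants: 26 4,5,6-trimethoxybenzene-1,3-diol
Product: 27 2,6-dihydroxy-3,4,5-trimethoxybenzaldehyde
Conditions: MgCl2, Et3N, (CH2O)n, MeCN, 80 °C
Reagents that add atoms: paraformaldehyde (as formaldehyde), C=O
Why: Magnesium-mediated ortho-formylation of phenols can only take place at the single aromatic C–H, which lies between the two hydroxyls, so no regiochemical question arises.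

Step 20
Reactants: 27 2,6-dihydroxy-3,4,5-trimethoxybenzaldehyde
Product: 28 2-hydroxy-3,4,5-trimethoxy-6-(triisopropylsilyloxy)benzaldehyde
Conditions: i-Pr3SiCl (1.0 equiv), imidazole, DMF, 0 °C to rt
Reagents that add atoms: chlorotriisopropylsilane, CC(C)[Si](Cl)(C(C)C)C(C)C
Why: The two hydroxyls are equivalent, and after the first silylation the remaining one is held in a strong hydrogen bond to the formyl oxygen and is much less nucleophilic, so monosilylation should be favoured.

Step 21
Reactants: 28 2-hydroxy-3,4,5-trimethoxy-6-(triisopropylsilyloxy)benzaldehyde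
Product: 29 4,5,6-trimethoxy-3-(triisopropylsilyloxy)-2-vinylphenol
Conditions: CH3PPh3Br (2.5 equiv), KOt-Bu (2.4 equiv), THF, 0 °C to rt
Reagents that add atoms: methyltriphenylphosphonium bromide, C[P+](c1ccccc1)(c1ccccc1)c1ccccc1.[Br-]
Why: Wittig methylenation of a salicylaldehyde with excess ylide (the first equivalent only deprotonates the phenol) should give the ortho-vinylphenol, the bulky aryl silyl ether tolerating the alkoxide-free ylide.

Step 22
Reactants: 23 methyl (2E)-3-methyl-5-[(1S,2S)-1,2,3-trimethylcyclohex-3-en-1-yl]pent-2-en-1-yl carbonate, 29 4,5,6-trimethoxy-3-(triisopropylsilyloxy)-2-vinylphenol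
Product: 30 1-{[(3R)-3-methyl-5-[(1S,2S)-1,2,3-trimethylcyclohex-3-en-1-yl]pent-1-en-3-yl]oxy}-4,5,6-trimethoxy-3-(triisopropylsilyloxy)-2-vinylbenzene
Conditions: Pd2(dba)3·CHCl3 (2.5 mol %), N,N'-[(1R,2R)-cyclohexane-1,2-diyl]bis[2-(diphenylphosphanyl)benzamide] (7.5 mol %), CH2Cl2, rt
Reagents that add atoms: none
Why: In this Trost asymmetric allylic alkylation with a phenol nucleophile, zerovalent palladium ionises the (E)-carbonate to a π-allyl complex and the phenoxide attacks its more substituted terminus inside the chiral ligand pocket, so the ligand alone sets the tertiary ether carbon (future C2), independently of the remote ring stereocentres.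

Step 23
Reactants: 30 1-{[(3R)-3-methyl-5-[(1S,2S)-1,2,3-trimethylcyclohex-3-en-1-yl]pent-1-en-3-yl]oxy}-4,5,6-trimethoxy-3-(triisopropylsilyloxy)-2-vinylbenzene
Product: 31 triisopropyl{[(2R)-6,7,8-trimethoxy-2-methyl-2-{2-[(1S,2S)-1,2,3-trimethylcyclohex-3-en-1-yl]ethyl}-2H-chromen-5-yl]oxy}silane
Conditions: second-generation Grubbs catalyst (5 mol %), CH2Cl2, 40 °C
Reagents that add atoms: none
Why: Ring-closing metathesis of the styrene and the allylic vinyl group should close the pyran ring at C3=C4 with loss of ethylene, the trisubstituted ring alkene being too hindered to take part.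

Step 24
Reactants: 31 triisopropyl{[(2R)-6,7,8-trimethoxy-2-methyl-2-{2-[(1S,2S)-1,2,3-trimethylcyclohex-3-en-1-yl]ethyl}-2H-chromen-5-yl]oxy}silane
Product: 32 (2R)-6,7,8-trimethoxy-2-methyl-2-{2-[(1S,2S)-1,2,3-trimethylcyclohex-3-en-1-yl]ethyl}-2H-chromen-5-ol (CNP0185215.2)
Conditions: n-Bu4NF, THF, 0 °C; work-up away from strong light and heat
Reagents that add atoms: none
Why: Fluoride cleaves the aryl silyl ether under mild non-acidic conditions that spare the acid-sensitive chromene; light and heat are avoided because 2H-chromenes can racemise at C2 by reversible 6π ring opening.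

## Compound list

1 | (E)-3-methylpent-3-en-2-one | C/C=C(\C)C(C)=O | starting material
2 | lithium (E)-3-methylpenta-1,3-dien-2-olate | [Li+].[O-]C(=C)/C(C)=C/C | intermediate
3 | (E)-3-methyl-2-(triisopropylsilyloxy)penta-1,3-diene | C=C(O[Si](C(C)C)(C(C)C)C(C)C)/C(C)=C/C | intermediate
4 | 2-methylenepropane-1,3-diol | C=C(CO)CO | starting material
5 | 2-[(triisopropylsilyloxy)methyl]prop-2-en-1-ol | C=C(CO)CO[Si](C(C)C)(C(C)C)C(C)C | intermediate
6 | 2-[(triisopropylsilyloxy)methyl]prop-2-enal | C=C(CO[Si](C(C)C)(C(C)C)C(C)C)C=O | intermediate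
7 | (1S,2R)-2,3-dimethyl-4-(triisopropylsilyloxy)-1-[(triisopropylsilyloxy)methyl]cyclohex-3-ene-1-carbaldehyde, formyl cis to the C2' methyl | CC(C)[Si](OC[C@]1(C=O)CCC(O[Si](C(C)C)(C(C)C)C(C)C)=C(C)[C@H]1C)(C(C)C)C(C)C | intermediate
8 | [(1R,2S)-2,3-dimethyl-4-(triisopropylsilyloxy)-1-[(triisopropylsilyloxy)methyl]cyclohex-3-en-1-yl]methanol | CC(C)[Si](OC[C@]1(CO)CCC(O[Si](C(C)C)(C(C)C)C(C)C)=C(C)[C@H]1C)(C(C)C)C(C)C | intermediate
9 | [(1S,2S)-2,3-dimethyl-4-(triisopropylsilyloxy)-1-[(triisopropylsilyloxy)methyl]cyclohex-3-en-1-yl]methyl methanesulfonate | CC(C)[Si](OC[C@]1(COS(C)(=O)=O)CCC(O[Si](C(C)C)(C(C)C)C(C)C)=C(C)[C@H]1C)(C(C)C)C(C)C | intermediate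
10 | triisopropyl{[(1R,2S)-1,2,3-trimethyl-4-(triisopropylsilyloxy)cyclohex-3-en-1-yl]methoxy}silane | CC(C)[Si](OC[C@]1(C)CCC(O[Si](C(C)C)(C(C)C)C(C)C)=C(C)[C@H]1C)(C(C)C)C(C)C | intermediate
11 | cesium (3S,4R)-2,3,4-trimethyl-4-[(triisopropylsilyloxy)methyl]cyclohex-1-en-1-olate | CC(C)[Si](OC[C@]1(C)CCC([O-])=C(C)[C@H]1C)(C(C)C)C(C)C.[Cs+] | intermediate
12 | (3S,4R)-2,3,4-trimethyl-4-[(triisopropylsilyloxy)methyl]cyclohex-1-en-1-yl trifluoromethanesulfonate | CC(C)[Si](OC[C@]1(C)CCC(OS(=O)(=O)C(F)(F)F)=C(C)[C@H]1C)(C(C)C)C(C)C | intermediate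
13 | triisopropyl{[(1R,2R)-1,2,3-trimethylcyclohex-3-en-1-yl]methoxy}silane | CC(C)[Si](OC[C@]1(C)CCC=C(C)[C@H]1C)(C(C)C)C(C)C | intermediate
14 | [(1R,2R)-1,2,3-trimethylcyclohex-3-en-1-yl]methanol | OC[C@]1(C)CCC=C(C)[C@H]1C | intermediate
15 | (1R,2R)-1,2,3-trimethylcyclohex-3-ene-1-carbaldehyde | O=C[C@]1(C)CCC=C(C)[C@H]1C | intermediate
16 | (1S,2R)-1-ethenyl-1,2,3-trimethylcyclohex-3-ene | C=C[C@]1(C)CCC=C(C)[C@H]1C | intermediate
17 | ethyl acetoacetate | CCOC(=O)CC(C)=O | starting material
18 | tetramethylammonium enolate of ethyl acetoacetate, (E) form | CCOC(=O)/C=C(\C)[O-].C[N+](C)(C)C | intermediate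
19 | ethyl (2E)-3-{[(trifluoromethyl)sulfonyl]oxy}but-2-enoate | CCOC(=O)/C=C(\C)OS(=O)(=O)C(F)(F)F | intermediate
20 | 9-{2-[(1R,2S)-1,2,3-trimethylcyclohex-3-en-1-yl]ethyl}-9-borabicyclo[3.3.1]nonane | B1(CC[C@]2(C)CCC=C(C)[C@H]2C)C2CCCC1CCC2 | intermediate
21 | ethyl (2E)-3-methyl-5-[(1S,2S)-1,2,3-trimethylcyclohex-3-en-1-yl]pent-2-enoate | CCOC(=O)/C=C(\C)CC[C@]1(C)CCC=C(C)[C@H]1C | intermediate
22 | (2E)-3-methyl-5-[(1S,2S)-1,2,3-trimethylcyclohex-3-en-1-yl]pent-2-en-1-ol | OC/C=C(\C)CC[C@]1(C)CCC=C(C)[C@H]1C | intermediate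
23 | methyl (2E)-3-methyl-5-[(1S,2S)-1,2,3-trimethylcyclohex-3-en-1-yl]pent-2-en-1-yl carbonate | COC(=O)OC/C=C(\C)CC[C@]1(C)CCC=C(C)[C@H]1C | intermediate
24 | 1,2,3-trimethoxybenzene | COc1cccc(OC)c1OC | starting material
25 | 1,5-dibromo-2,3,4-trimethoxybenzene | COc1c(Br)cc(Br)c(OC)c1OC | intermediate
26 | 4,5,6-trimethoxybenzene-1,3-diol | COc1c(O)cc(O)c(OC)c1OC | intermediate
27 | 2,6-dihydroxy-3,4,5-trimethoxybenzaldehyde | COc1c(O)c(C=O)c(O)c(OC)c1OC | intermediate
28 | 2-hydroxy-3,4,5-trimethoxy-6-(triisopropylsilyloxy)benzaldehyde | COc1c(O)c(C=O)c(O[Si](C(C)C)(C(C)C)C(C)C)c(OC)c1OC | intermediate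
29 | 4,5,6-trimethoxy-3-(triisopropylsilyloxy)-2-vinylphenol | C=Cc1c(O)c(OC)c(OC)c(OC)c1O[Si](C(C)C)(C(C)C)C(C)C | intermediate
30 | 1-{[(3R)-3-methyl-5-[(1S,2S)-1,2,3-trimethylcyclohex-3-en-1-yl]pent-1-en-3-yl]oxy}-4,5,6-trimethoxy-3-(triisopropylsilyloxy)-2-vinylbenzene | C=Cc1c(O[Si](C(C)C)(C(C)C)C(C)C)c(OC)c(OC)c(OC)c1O[C@](C)(CC[C@]1(C)CCC=C(C)[C@H]1C)C=C | intermediate
31 | triisopropyl{[(2R)-6,7,8-trimethoxy-2-methyl-2-{2-[(1S,2S)-1,2,3-trimethylcyclohex-3-en-1-yl]ethyl}-2H-chromen-5-yl]oxy}silane | COc1c(O[Si](C(C)C)(C(C)C)C(C)C)c2c(c(OC)c1OC)O[C@](C)(CC[C@]1(C)CCC=C(C)[C@H]1C)C=C2 | intermediate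
32 | (2R)-6,7,8-trimethoxy-2-methyl-2-{2-[(1S,2S)-1,2,3-trimethylcyclohex-3-en-1-yl]ethyl}-2H-chromen-5-ol | COc1c(O)c2c(c(OC)c1OC)O[C@](C)(CC[C@]1(C)CCC=C(C)[C@H]1C)C=C2 | target

## Step count and risks

Total step count: 24. Longest linear sequence: 17 steps (steps 2, 3, 4–12, 14–16, 22–24).

Steps most likely to fail:

1. Step 4. The formyl group may take the exo orientation, as 2-substituted acroleins do with cyclic dienes, which would put CHO trans to the C2' methyl; discrimination between the enal faces may also be incomplete. The fallback exchanges the roles of the two one-carbon arms. It sets out from 3 and 6 and uses the enantiomeric (R)-configured oxazaborolidinium catalyst, so that exo addition gives the C1' epimer of 7, the exo aldehyde F1, with the correct C2' configuration. In F1 the formyl carbon is the chain carbon and the silyloxymethyl arm is the future methyl group. Wittig methylenation (CH3PPh3Br, KOt-Bu, THF) should give the vinyl silyl enol ether F2. CsF and PhN(SO2CF3)2 in 1,2-dimethoxyethane should convert it, by way of the cesium enolate F3, into the enol triflate F4. Formate reduction (Pd(OAc)2, PPh3, HCO2H, n-Bu3N, DMF) should give the diene silyl ether F5, and n-Bu4NF the neopentyl alcohol F6. Mesylation (CH3SO2Cl, Et3N) gives the mesylate F7, and LiEt3BH in hot THF should then give 16, where the route is rejoined.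

2. Step 22. The phenol carries two ortho substituents, so attack at the hindered terminus of the π-allyl complex may be slow, which would favour the linear ether or erode enantioselectivity. The fallback builds the pyran ring by condensation instead of etherification and metathesis. It sets out from 22 and 26. MnO2 oxidation of 22 in CH2Cl2 should give the enal F8. Heating F8 with the resorcinol 26 and ethylenediammonium diacetate in toluene should bring about C-alkylation at the only free ring position followed by oxa-6π electrocyclisation, giving the chromene directly. This gives up catalyst control at C2: 32 would form together with its C2 epimer F9, and the two are separated by preparative HPLC on a chiral stationary phase. The route is rejoined at 32.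

3. Step 7. Hydride may attack sulfur instead of the hindered neopentyl carbon, returning alcohol 8, or the displacement may be too slow. The fallback removes the oxygen at the aldehyde stage. It sets out from 7, which is condensed with p-toluenesulfonyl hydrazide in THF to give the tosylhydrazone F10. Reduction with catecholborane in CHCl3 at 0 °C followed by NaOAc·3H2O at reflux should give 10 with loss of dinitrogen and sulfinate, and the route is rejoined at 10.

Further compounds

F1 | step 4 | (1R,2R)-2,3-dimethyl-4-(triisopropylsilyloxy)-1-[(triisopropylsilyloxy)methyl]cyclohex-3-ene-1-carbaldehyde, formyl trans to the C2' methyl | O=C[C@]1(CO[Si](C(C)C)(C(C)C)C(C)C)CCC(O[Si](C(C)C)(C(C)C)C(C)C)=C(C)[C@H]1C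
F2 | step 4 | vinyl silyl enol ether: 1-ethenyl-2,3-dimethyl-4-(triisopropylsilyloxy)-1-[(triisopropylsilyloxy)methyl]cyclohex-3-ene, vinyl trans to the C2' methyl | C=C[C@]1(CO[Si](C(C)C)(C(C)C)C(C)C)CCC(O[Si](C(C)C)(C(C)C)C(C)C)=C(C)[C@H]1C
F3 | step 4 | cesium enolate: cesium 4-ethenyl-2,3-dimethyl-4-[(triisopropylsilyloxy)methyl]cyclohex-1-en-1-olate | C=C[C@]1(CO[Si](C(C)C)(C(C)C)C(C)C)CCC([O-])=C(C)[C@H]1C.[Cs+]
F4 | step 4 | enol triflate: 4-ethenyl-2,3-dimethyl-4-[(triisopropylsilyloxy)methyl]cyclohex-1-en-1-yl trifluoromethanesulfonate | C=C[C@]1(CO[Si](C(C)C)(C(C)C)C(C)C)CCC(OS(=O)(=O)C(F)(F)F)=C(C)[C@H]1C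
F5 | step 4 | diene silyl ether: [(1-ethenyl-2,3-dimethylcyclohex-3-en-1-yl)methoxy]triisopropylsilane | C=C[C@]1(CO[Si](C(C)C)(C(C)C)C(C)C)CCC=C(C)[C@H]1C
F6 | step 4 | neopentyl alcohol: (1-ethenyl-2,3-dimethylcyclohex-3-en-1-yl)methanol, hydroxymethyl cis to the C2' methyl | C=C[C@]1(CO)CCC=C(C)[C@H]1C
F7 | step 4 | mesylate: (1-ethenyl-2,3-dimethylcyclohex-3-en-1-yl)methyl methanesulfonate | C=C[C@]1(COS(C)(=O)=O)CCC=C(C)[C@H]1C
F8 | step 22 | (2E)-3-methyl-5-[(1S,2S)-1,2,3-trimethylcyclohex-3-en-1-yl]pent-2-enal | O=C/C=C(\C)CC[C@]1(C)CCC=C(C)[C@H]1C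
F9 | step 22 | (2S)-6,7,8-trimethoxy-2-methyl-2-{2-[(1S,2S)-1,2,3-trimethylcyclohex-3-en-1-yl]ethyl}-2H-chromen-5-ol (C2 epimer of 32) | COc1c(O)c2c(c(OC)c1OC)O[C@@](C)(CC[C@]1(C)CCC=C(C)[C@H]1C)C=C2
F10 | step 7 | (E)-tosylhydrazone of aldehyde 7 | CC(C)[Si](OC[C@]1(/C=N/NS(=O)(=O)c2ccc(C)cc2)CCC(O[Si](C(C)C)(C(C)C)C(C)C)=C(C)[C@H]1C)(C(C)C)C(C)C
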